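## The problem

Compound 21 is a 2,3-dihydro-1-benzofuran whose C2 carries a 4-hydroxy-3,5-dimethoxyphenyl ring and whose C3 carries a hydroxymethyl group. The fused benzo ring bears a methoxy group at C7 and an (E)-propenoic acid at C5. A synthesis has to join two oxygenated aryl units and close the five-membered ring along its O1–C2–C3 edge. The two stereocentres are adjacent and trans (C2 is S, C3 is R); trans is the more stable arrangement, but no resident centre can dictate absolute configuration, so it must come from a reagent or catalyst. C3 is configurationally robust, whereas C2 is a benzylic ether para to a phenol and can open to a para-quinone methide once that phenol is free. C3 can therefore correct C2 but not the reverse, and C2 is best made with the phenol masked. The electron-rich phenol (oxidation), the cinnamic acid (conjugate addition, reduction) and the ionisable C2–O1 bond (strong acid) rule out rough conditions late in the route. The decisive feature is that C2 carries only the aryl ring, a hydrogen and its two ring bonds to O1 and C3: it is a benzylidene unit lodged between a phenol oxygen and a benzylic carbon, and the other four ring atoms O1–C7a–C3a–C3 form the skeleton of an ortho-quinone methide.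

## Retrosynthesis

**Periphery (21 back to 18).** One hydroxide treatment of 20 unveils both the carboxylic acid (from the methyl ester) and the phenol (from the pivalate). Fluoride frees the primary alcohol of 20 from silyl ether 19. The C5–vinyl bond of 19 is cut back to aryl bromide 18 (Heck reaction with methyl acrylate). Carrying the acrylate, or an aldehyde precursor, through ring formation was rejected: a sulfur ylide would cyclopropanate the first and epoxidise the second, whereas bromine para to O1 is inert to ylide and carbonate. Compound 18 holds the full ring system and both stereocentres but only robust groups. The forward steps need only be mild towards C2, which an amine-base Heck reaction, buffered fluoride and lithium hydroxide near room temperature provide.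

**Ring (18 back to 5 and 14).** In 18 the bonds C2–C3 and O1–C2 are cut together. C2 leaves as a one-carbon benzylidene unit, the ylide 16 of a chiral sulfide, and O1–C7a–C3a–C3 remains as ortho-quinone methide 15. Cutting O1–C7a or C3–C3a instead leaves an open chain whose two stereocentres still have to be made. The double cut makes the ring, two bonds and both centres in one operation from two fragments of similar size. Neither partner can be stored: base releases 15 from sulfone 5 (loss of sulfinate) and 16 from sulfonium salt 14; they combine to betaine 17, which closes. Precursor 5 is racemic and achiral in effect; the only stereochemical information in 14 is its C2-symmetric thiolane ring. The forward step must capture the methide chemoselectively, give the trans ring, and be face-selective at the ylide carbon. Three choices follow: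
- A pivalate on the syringyl oxygen: an acyl group suppresses ionisation of 14 to a para-quinone methide and, unlike an acetate, is not handed on to phenoxides.
- A tert-butyldiphenylsilyl ether on the primary oxygen: it is no leaving group β to the sulfone and survives the acid used to make 5.
- A tetrafluoroborate counter-ion: the S-alkylation cannot reverse.

**Sulfone (5 back to 1).** Sulfone 5 is cut at C–S to benzylic alcohol 4 and p-toluenesulfinic acid; ortho-hydroxybenzylic alcohols exchange OH for sulfinate under mild acid. The silyl ether of 4 comes from the primary hydroxyl of triol 3, the diol of 3 from the vinyl group of 2, and that vinyl group from the aldehyde of commercial 1. Direct addition of an oxymethyl organometallic to 1 looks shorter but needs a tin or silicon reagent and a protected phenol. Olefination and dihydroxylation use stock reagents and tolerate the free phenol and the bromide. No stereocontrol is needed, because the carbinol/sulfonyl carbon becomes planar in 15.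

**Sulfonium salt (14 back to 6 and 10).** Salt 14 is cut at S–CH2 into benzylic bromide 9 and (2S,5S)-2,5-dimethylthiolane 13. Bromide 9 goes back through alcohol 8 and aldehyde 7 to syringaldehyde 6; the pivalate is installed first so that no free para-hydroxybenzyl halide is ever present. Thiolane 13 comes from dimesylate 11 of (2R,5R)-hexane-2,5-diol 10 and sodium sulfide by two inversions via thiolate 12. This sulfide is chosen because either enantiomer is two steps from a commercial diol, its C2 symmetry allows only one sulfonium isomer, and it is released unchanged in the annulation and can be recovered.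

## Roads not taken

Alternative 1: The cut is O1–C7a. The ring would be closed last by palladium-catalysed intramolecular aryl ether formation (Pd(OAc)2 with a bulky di-tert-butyl biaryl phosphine) between the secondary C2 hydroxyl of open-chain alcohol A1 and its ortho aryl triflate, giving A2. Both stereocentres of A1 would come from an auxiliary-controlled syn aldol reaction.
- Merits: the aldol sets two adjacent centres in a predictable absolute sense; the closure touches neither centre, since the new bond forms at oxygen; the acrylate can already be in place.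
- Weak points: the palladium alkoxide of a secondary benzylic alcohol has a β-hydrogen, so oxidation to the ketone competes with C–O reductive elimination. The triflate carbon is flanked by a methoxy group and the branched side chain. The route is long: the aryl–CH2–CO unit must be built with a masked ortho phenol, the auxiliary attached and removed, the primary alcohol differentiated, the phenol unmasked and triflated, and the methoxymethyl ether finally removed with acid from a compound whose C2–O1 bond is acid-labile.
- Comparison: this road is stereochemically more certain than the chosen one, whose sense and level of induction still have to be established. The chosen plan sets against this its convergence (two fragments of four steps each, ring and both centres in one step, eight steps in the longest line), no metal-catalysed bond formation at a crowded carbon, and a recoverable source of chirality.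

Alternative 2: The cuts are C2–aryl and C3–C3a, with a C2–B bond standing in for C2–O. A boron ate complex formed in the flask from an aryllithium and an (E)-alkenylboronic ester would react with an aryl triflate under Pd(OAc)2 and a chiral MandyPhos bisphosphine. The arylpalladium species bonds to C3 while the syringyl group migrates from boron to C2, anti across the alkene, giving boronic ester A3.
- Merits: three simple achiral components; both centres from a catalytic amount of chiral ligand; relative configuration fixed by a stereospecific 1,2-shift.
- Weak points: A3 is still open-chain. Oxidising C–B puts a hydroxyl at C2 with retention, exactly where O1 must sit, but O1 is already on the benzo ring as a methoxymethyl ether. The ring can then close only by substitution at C2: either by two inversions, or through the benzylic cation, which discards the C2 configuration so that only C3 of A3 counts. The electron-rich, doubly meta-substituted migrating group and a triflate ortho to an alkoxy group are both demanding for this coupling. The future C5 carries a benzoate that needs further steps to become the acrylic acid.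
- Comparison: this road is better in that chirality is catalytic and its key step belongs to a demonstrated reaction class. The chosen plan answers with ring closure in the same step as the stereocentres, a one-step Heck introduction of the side chain, and a sulfide that is stoichiometric but recovered.

Alternative 3: The cut is C3–C3a, which in retrosynthesis expands the dihydrofuran to a chromanone. Enantioenriched flavanone A4, treated with PhI(OAc)2 and H2SO4 in trimethyl orthoformate, would form its ketal, be iodinated at C3, and undergo a 1,2-shift of the fused aryl carbon from the ketal carbon to C3 as iodobenzene departs. The old carbonyl carbon becomes a methyl ester and the product is trans ester A5.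
- Merits: the ring contraction is a known reaction of flavanones and gives trans products; A5 maps onto 18 after reduction and silylation.
- Weak points: the single stereocentre of A4 needs its own asymmetric step and must then survive strong acid, although flavanones racemise by ring opening to the chalcone, especially with an oxygenated 2-aryl group. Under the same oxidising conditions an electron-rich 2-aryl group can migrate instead, giving an isoflavone. Acetophenone A6, needed for A4, is not a stock compound. The methyl ester of A5 must be reduced beside an aryl pivalate.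
- Comparison: the key step of this road is precedented where the chosen one is not, which is a real advantage. The chosen plan is shorter to 18, forms both centres under basic conditions that cannot racemise them, and avoids strong acid. Ester A5 is therefore kept in reserve as the meeting point of a fallback.

Key step: step 11

Assumption: the thiolanium ylide is taken to react through the same open face as in its benzylidene transfer to aldehydes, where the (2R,5R) sulfide gives (S,S)-diaryl epoxides; because the aryl group and the neighbouring ring carbon exchange CIP rank between an epoxide and this dihydrofuran, that face corresponds to 2R here, so the (2S,5S) sulfide from the (2R,5R) diol is used for 2S, and the enantiomeric diol would be substituted without other change if the sense proved opposite.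

Step 1
Reactants: 1 5-bromo-2-hydroxy-3-methoxybenzaldehyde
Product: 2 4-bromo-2-ethenyl-6-methoxyphenol
Conditions: Ph3PCH3Br (2.5 equiv), KOtBu (2.5 equiv), THF, 0 °C to rt
Reagents that add atoms: methyltriphenylphosphonium bromide, C[P+](c1ccccc1)(c1ccccc1)c1ccccc1.[Br-]
Why: Wittig methylenation; one equivalent of base is consumed by the phenol and the phenoxide aldehyde still reacts at room temperature, as is usual for salicylaldehydes; no stereocentre is formed.

Step 2
Reactants: 2 4-bromo-2-ethenyl-6-methoxyphenol
Product: 3 1-(5-bromo-2-hydroxy-3-methoxyphenyl)ethane-1,2-diol (racemic)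
Conditions: OsO4 (2 mol%), NMO (1.5 equiv), acetone/H2O, rt
Reagents that add atoms: N-methylmorpholine N-oxide, C[N+]1([O-])CCOCC1; water, O; osmium tetroxide (catalytic oxygen carrier), O=[Os](=O)(=O)=O
Why: Catalytic osmium dihydroxylation with an amine oxide as terminal oxidant; the electron-rich styrene is a good substrate, and the diol may be racemic because its carbinol carbon becomes planar again in step 11.

Step 3
Reactants: 3 1-(5-bromo-2-hydroxy-3-methoxyphenyl)ethane-1,2-diol (racemic)
Product: 4 4-bromo-2-[2-{[tert-butyl(diphenyl)silyl]oxy}-1-hydroxyethyl]-6-methoxyphenol (racemic)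
Conditions: TBDPSCl (1.05 equiv), imidazole, CH2Cl2/DMF, 0 °C
Reagents that add atoms: tert-butyl(chloro)diphenylsilane, CC(C)(C)[Si](Cl)(c1ccccc1)c1ccccc1
Why: Chemoselective silylation; the bulky chlorosilane takes the primary hydroxyl well ahead of the secondary benzylic one and of the phenol, which is flanked by two ortho substituents.

Step 4
Reactants: 4 4-bromo-2-[2-{[tert-butyl(diphenyl)silyl]oxy}-1-hydroxyethyl]-6-methoxyphenol (racemic)
Product: 5 4-bromo-2-[2-{[tert-butyl(diphenyl)silyl]oxy}-1-(4-methylbenzenesulfonyl)ethyl]-6-methoxyphenol (racemic)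
Conditions: p-TolSO2H (1.5 equiv), MgSO4, CH2Cl2, rt
Reagents that add atoms: 4-methylbenzenesulfinic acid, Cc1ccc(cc1)S(=O)O
Why: Acid-mediated substitution of an ortho-hydroxybenzylic alcohol by a sulfinic acid, the standard entry to 2-(1-sulfonylalkyl)phenols; the ortho hydroxyl assists ionisation and the sulfur of the sulfinate captures the cation; the diphenyl silyl ether is chosen because it tolerates this acid.

Step 5
Reactants: 6 syringaldehyde (4-hydroxy-3,5-dimethoxybenzaldehyde)
Product: 7 4-formyl-2,6-dimethoxyphenyl 2,2-dimethylpropanoate
Conditions: PivCl, Et3N, DMAP (cat.), CH2Cl2, 0 °C to rt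
Reagents that add atoms: pivaloyl chloride, CC(C)(C)C(=O)Cl
Why: DMAP-catalysed acylation of the phenol; the pivalate will later resist carbonate and phenoxide and keeps the benzylic position from ionising.

Step 6
Reactants: 7 4-formyl-2,6-dimethoxyphenyl 2,2-dimethylpropanoate
Product: 8 4-(hydroxymethyl)-2,6-dimethoxyphenyl 2,2-dimethylpropanoate
Conditions: NaBH4, THF/MeOH, 0 °C
Reagents that add atoms: none
Why: Borohydride reduction of the aldehyde; the aryl pivalate, shielded by two ortho methoxy groups, is left intact at 0 °C.

Step 7
Reactants: 8 4-(hydroxymethyl)-2,6-dimethoxyphenyl 2,2-dimethylpropanoate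
Product: 9 4-(bromomethyl)-2,6-dimethoxyphenyl 2,2-dimethylpropanoate
Conditions: PBr3 (0.4 equiv), CH2Cl2, 0 °C
Reagents that add atoms: phosphorus tribromide, BrP(Br)Br
Why: Conversion of a benzylic alcohol to the bromide by SN2 displacement of its phosphite ester.

Step 8
Reactants: 10 (2R,5R)-hexane-2,5-diol
Product: 11 (2R,5R)-hexane-2,5-diyl dimethanesulfonate
Conditions: MsCl, Et3N, CH2Cl2, −20 to 0 °C
Reagents that add atoms: methanesulfonyl chloride, CS(=O)(=O)Cl
Why: Mesylation of both secondary alcohols; only O–S bonds form, so both carbon centres keep their configuration.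

Step 9
Reactants: 11 (2R,5R)-hexane-2,5-diyl dimethanesulfonate
Product: 13 (2S,5S)-2,5-dimethylthiolane, via monothiolate 12 (not isolated)
Conditions: Na2S·9H2O, DMSO, rt
Reagents that add atoms: sodium sulfide, [Na+].[Na+].[S-2]
Why: Double SN2 displacement by sulfide, each with inversion, so the (2R,5R) dimesylate gives the (2S,5S) thiolane; the second displacement is a 5-exo-tet closure of thiolate 12.

Step 10
Reactants: 9 4-(bromomethyl)-2,6-dimethoxyphenyl 2,2-dimethylpropanoate; 13 (2S,5S)-2,5-dimethylthiolane
Product: 14 (2S,5S)-1-{[3,5-dimethoxy-4-(pivaloyloxy)phenyl]methyl}-2,5-dimethylthiolan-1-ium tetrafluoroborate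
Conditions: AgBF4 (1.05 equiv), CH2Cl2, 0 °C to rt, dark
Reagents that add atoms: silver tetrafluoroborate, [Ag+].F[B-](F)(F)F
Why: S-Alkylation of the sulfide by the benzylic bromide, driven by precipitation of AgBr; the non-nucleophilic counter-ion prevents reversal, and sulfur is not a stereocentre because the ring is C2-symmetric.

Step 11
Reactants: 5 4-bromo-2-[2-{[tert-butyl(diphenyl)silyl]oxy}-1-(4-methylbenzenesulfonyl)ethyl]-6-methoxyphenol (racemic); 14 (2S,5S)-1-{[3,5-dimethoxy-4-(pivaloyloxy)phenyl]methyl}-2,5-dimethylthiolan-1-ium tetrafluoroborate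
Product: 18 4-[(2S,3R)-5-bromo-3-{[tert-butyl(diphenyl)silyl]oxymethyl}-7-methoxy-2,3-dihydro-1-benzofuran-2-yl]-2,6-dimethoxyphenyl 2,2-dimethylpropanoate, via ortho-quinone methide 15 (not isolated), via sulfonium ylide 16 (not isolated), via phenoxide betaine 17 (not isolated)
Conditions: Cs2CO3 (3 equiv), 14 (1.3 equiv), CH2Cl2, 0 °C to rt
Reagents that add atoms: none
Why: Proposed new method: Cs2CO3 deprotonates the phenol of 5, which expels p-toluenesulfinate to give ortho-quinone methide 15, and in equilibrium deprotonates 14 to benzyl ylide 16; the ylide carbon adds to the exocyclic methide carbon (C2–C3), the ring re-aromatises to phenoxide betaine 17, and the phenoxide displaces the neutral thiolane at the benzylic carbon (O1–C2). The closest known reaction types are the (4+1) annulation of sulfone-derived ortho-quinone methides with carbonyl-stabilised sulfur ylides, which gives trans-2,3-dihydrobenzofurans, and asymmetric benzylidene transfer from this C2-symmetric thiolanium ylide to aldehydes; new here is the pairing of a semi-stabilised benzyl ylide with a methide bearing an enolisable alkyl substituent. The one ring formed, the dihydrofuran, closes by 5-exo-tet SN2 displacement with inversion at C2. C2 is controlled by the sulfide: its two methyl groups leave one face of the ylide carbon open, which fixes the sulfonium carbon of 17 as R and, after inversion, C2 as S. C3 is set in the same C–C bond formation, which does not reverse because it restores aromaticity; an open transition state that keeps the ylide aryl group away from the silyloxymethyl group leads to the betaine that closes to the trans ring. The step needs the phenoxide to eliminate sulfinate and not be benzylated by 14; the phenoxide is flanked by two ortho substituents and the elimination is intramolecular, while the pivalate keeps 14 from ionising to a para-quinone methide. It also needs capture of 15 to outrun its tautomerisation to the enol ether; slow heterogeneous generation of 15 in the presence of excess 14 is intended to secure this.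

Step 12
Reactants: 18 4-[(2S,3R)-5-bromo-3-{[tert-butyl(diphenyl)silyl]oxymethyl}-7-methoxy-2,3-dihydro-1-benzofuran-2-yl]-2,6-dimethoxyphenyl 2,2-dimethylpropanoate
Product: 19 methyl (E)-3-[(2S,3R)-3-{[tert-butyl(diphenyl)silyl]oxymethyl}-2-[3,5-dimethoxy-4-(pivaloyloxy)phenyl]-7-methoxy-2,3-dihydro-1-benzofuran-5-yl]prop-2-enoate
Conditions: methyl acrylate (3 equiv), Pd(OAc)2 (5 mol%), P(o-tol)3 (12 mol%), Et3N, DMF, 90 °C
Reagents that add atoms: methyl acrylate, C=CC(=O)OC
Why: Heck reaction; oxidative addition of the aryl bromide to zerovalent palladium, syn insertion of the acrylate and syn β-hydride elimination give the (E)-cinnamate; the stereocentres are remote from the reacting carbon, and the silyl ether and pivalate are inert to amine base.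

Step 13
Reactants: 19 methyl (E)-3-[(2S,3R)-3-{[tert-butyl(diphenyl)silyl]oxymethyl}-2-[3,5-dimethoxy-4-(pivaloyloxy)phenyl]-7-methoxy-2,3-dihydro-1-benzofuran-5-yl]prop-2-enoate
Product: 20 methyl (E)-3-[(2S,3R)-2-[3,5-dimethoxy-4-(pivaloyloxy)phenyl]-3-(hydroxymethyl)-7-methoxy-2,3-dihydro-1-benzofuran-5-yl]prop-2-enoate
Conditions: Bu4NF, AcOH, THF, rt
Reagents that add atoms: none
Why: Fluoride cleavage of the silyl ether, driven by Si–F bond formation; acetic acid buffers the alkoxide so that neither ester is touched and no stereocentre is at risk.

Step 14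
Reactants: 20 methyl (E)-3-[(2S,3R)-2-[3,5-dimethoxy-4-(pivaloyloxy)phenyl]-3-(hydroxymethyl)-7-methoxy-2,3-dihydro-1-benzofuran-5-yl]prop-2-enoate
Product: 21 (E)-3-[(2S,3R)-2-(4-hydroxy-3,5-dimethoxyphenyl)-3-(hydroxymethyl)-7-methoxy-2,3-dihydro-1-benzofuran-5-yl]prop-2-enoic acid
Conditions: LiOH·H2O (6 equiv), degassed THF/MeOH/H2O, rt to 40 °C, under argon; then 1 M HCl to pH 3
Reagents that add atoms: lithium hydroxide, [Li+].[OH-]; water, O
Why: Saponification of the methyl ester and of the aryl pivalate by hydroxide, then acidification; exclusion of air and low temperature protect the syringyl phenoxide from oxidation and from opening the ring at C2.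

## Compound list

1 | 5-bromo-2-hydroxy-3-methoxybenzaldehyde | COc1cc(Br)cc(C=O)c1O | starting material
2 | 4-bromo-2-ethenyl-6-methoxyphenol | COc1cc(Br)cc(C=C)c1O | intermediate
3 | 1-(5-bromo-2-hydroxy-3-methoxyphenyl)ethane-1,2-diol (racemic) | COc1cc(Br)cc(C(O)CO)c1O | intermediate
4 | 4-bromo-2-[2-{[tert-butyl(diphenyl)silyl]oxy}-1-hydroxyethyl]-6-methoxyphenol (racemic) | COc1cc(Br)cc(C(O)CO[Si](c2ccccc2)(c2ccccc2)C(C)(C)C)c1O | intermediate
5 | 4-bromo-2-[2-{[tert-butyl(diphenyl)silyl]oxy}-1-(4-methylbenzenesulfonyl)ethyl]-6-methoxyphenol (racemic) | COc1cc(Br)cc(C(CO[Si](c2ccccc2)(c2ccccc2)C(C)(C)C)S(=O)(=O)c2ccc(C)cc2)c1O | intermediate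
6 | syringaldehyde (4-hydroxy-3,5-dimethoxybenzaldehyde) | COc1cc(C=O)cc(OC)c1O | starting material
7 | 4-formyl-2,6-dimethoxyphenyl 2,2-dimethylpropanoate | COc1cc(C=O)cc(OC)c1OC(=O)C(C)(C)C | intermediate
8 | 4-(hydroxymethyl)-2,6-dimethoxyphenyl 2,2-dimethylpropanoate | COc1cc(CO)cc(OC)c1OC(=O)C(C)(C)C | intermediate
9 | 4-(bromomethyl)-2,6-dimethoxyphenyl 2,2-dimethylpropanoate | COc1cc(CBr)cc(OC)c1OC(=O)C(C)(C)C | intermediate
10 | (2R,5R)-hexane-2,5-diol | C[C@@H](O)CC[C@@H](C)O | starting material
11 | (2R,5R)-hexane-2,5-diyl dimethanesulfonate | C[C@@H](OS(C)(=O)=O)CC[C@@H](C)OS(C)(=O)=O | intermediate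
12 | sodium (2S,5R)-5-(methanesulfonyloxy)hexane-2-thiolate | C[C@H]([S-])CC[C@@H](C)OS(C)(=O)=O.[Na+] | intermediate (not isolated)
13 | (2S,5S)-2,5-dimethylthiolane | C[C@H]1CC[C@H](C)S1 | intermediate
14 | (2S,5S)-1-{[3,5-dimethoxy-4-(pivaloyloxy)phenyl]methyl}-2,5-dimethylthiolan-1-ium tetrafluoroborate | C[C@H]1CC[C@H](C)[S+]1Cc1cc(OC)c(OC(=O)C(C)(C)C)c(OC)c1.F[B-](F)(F)F | intermediate
15 | 4-bromo-6-[2-{[tert-butyl(diphenyl)silyl]oxy}ethylidene]-2-methoxycyclohexa-2,4-dien-1-one (ortho-quinone methide, alkene geometry not defined) | COC1=CC(Br)=CC(=CCO[Si](c2ccccc2)(c2ccccc2)C(C)(C)C)C1=O | intermediate (not isolated)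
16 | (2S,5S)-1-{[3,5-dimethoxy-4-(pivaloyloxy)phenyl]methylide}-2,5-dimethylthiolan-1-ium (sulfonium ylide) | C[C@H]1CC[C@H](C)[S+]1[CH-]c1cc(OC)c(OC(=O)C(C)(C)C)c(OC)c1 | intermediate (not isolated)
17 | 4-bromo-2-[(2R,3R)-1-{[tert-butyl(diphenyl)silyl]oxy}-3-[3,5-dimethoxy-4-(pivaloyloxy)phenyl]-3-[(2S,5S)-2,5-dimethylthiolan-1-ium-1-yl]propan-2-yl]-6-methoxyphenolate (betaine) | COc1cc(Br)cc([C@H](CO[Si](c2ccccc2)(c2ccccc2)C(C)(C)C)[C@H](c2cc(OC)c(OC(=O)C(C)(C)C)c(OC)c2)[S+]2[C@@H](C)CC[C@@H]2C)c1[O-] | intermediate (not isolated)
18 | 4-[(2S,3R)-5-bromo-3-{[tert-butyl(diphenyl)silyl]oxymethyl}-7-methoxy-2,3-dihydro-1-benzofuran-2-yl]-2,6-dimethoxyphenyl 2,2-dimethylpropanoate (trans) | COc1cc([C@H]2Oc3c(OC)cc(Br)cc3[C@@H]2CO[Si](c4ccccc4)(c4ccccc4)C(C)(C)C)cc(OC)c1OC(=O)C(C)(C)C | intermediate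
19 | methyl (E)-3-[(2S,3R)-3-{[tert-butyl(diphenyl)silyl]oxymethyl}-2-[3,5-dimethoxy-4-(pivaloyloxy)phenyl]-7-methoxy-2,3-dihydro-1-benzofuran-5-yl]prop-2-enoate | COc1cc([C@H]2Oc3c(OC)cc(/C=C/C(=O)OC)cc3[C@@H]2CO[Si](c4ccccc4)(c4ccccc4)C(C)(C)C)cc(OC)c1OC(=O)C(C)(C)C | intermediate
20 | methyl (E)-3-[(2S,3R)-2-[3,5-dimethoxy-4-(pivaloyloxy)phenyl]-3-(hydroxymethyl)-7-methoxy-2,3-dihydro-1-benzofuran-5-yl]prop-2-enoate | COc1cc([C@H]2Oc3c(OC)cc(/C=C/C(=O)OC)cc3[C@@H]2CO)cc(OC)c1OC(=O)C(C)(C)C | intermediate
21 | (E)-3-[(2S,3R)-2-(4-hydroxy-3,5-dimethoxyphenyl)-3-(hydroxymethyl)-7-methoxy-2,3-dihydro-1-benzofuran-5-yl]prop-2-enoic acid | COc1cc([C@H]2Oc3c(OC)cc(/C=C/C(=O)O)cc3[C@@H]2CO)cc(OC)c1O | target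

## Step count and risks

Total: 14 steps. Longest linear sequence: 8 steps (steps 1–4, 11, 12–14; the line from 6 through steps 5–7 and 10 is equally long).

**Step 11 (key step, proposed new method).** The most likely failure is that methide 15 tautomerises or oligomerises faster than the ylide captures it. Other risks are that carbonate forms too little of ylide 16, that the phenoxide is benzylated by 14, and that the ylide adds with poor facial or trans selectivity. A wrong sense of induction is met by the enantiomeric diol, not by a new route. The fallback uses the established dirhodium-carbenoid C–H insertion; it sets out from 1 and 9 and comes back at 18.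
- Phenol 1 is alkylated with bromide 9 (K2CO3, DMF) to the aryl benzyl ether aldehyde F1.
- Wittig reaction with (methoxymethylidene)triphenylphosphorane gives the enol ether F2, which pyridinium chlorochromate oxidises to the methyl arylacetate F3.
- Diazo transfer (4-acetamidobenzenesulfonyl azide, DBU) gives the aryldiazoacetate F4.
- Rh2(R-PTTL)4, or its mirror-image catalyst (the sense to be assigned on the first run), inserts the carbenoid into the benzylic ether C–H bond at low temperature to give the cis ester F5, with C2 set by the catalyst.
- DBU epimerises C3 to the trans ester A5.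
- LiBH4 in THF at 0 °C reduces the methyl ester ahead of the doubly hindered aryl pivalate to the primary alcohol F6; if the pivalate were lost as well, it would be put back with PivCl.
- TBDPSCl/imidazole gives 18.

**Step 4.** Ionisation next to the electron-withdrawing silyloxymethyl group may be slow, and forcing it with stronger acid would strip the silyl ether or allow a hydride shift to the arylacetaldehyde. The fallback sets out from 3 and comes back at 5. The exchange is run before any silyl group is present: triol 3 with p-TolSO2Na in aqueous formic acid gives the hydroxy sulfone F7, which is silylated at the primary hydroxyl (TBDPSCl, imidazole, CH2Cl2, 0 °C) to give 5.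

**Step 3.** The phenol may be silylated in competition with the primary alcohol, giving mixtures. The fallback sets out from 3 and comes back at 4. Both the primary hydroxyl and the phenol are silylated on purpose (TBDPSCl in excess, imidazole, DMF) to the bis-silyl ether F8, and the aryl silyl ether alone is then cleaved with K2CO3 in methanol to give 4.

**Step 10.** The hindered sulfide may alkylate slowly, and silver-assisted ionisation of the electron-rich benzylic bromide may lead to Friedel–Crafts oligomerisation instead. The fallback sets out from 8 and 13 and comes back at 18. Alcohol 8 is converted at −78 °C into its triflate (Tf2O, 2,6-di-tert-butylpyridine, CH2Cl2) and trapped at once by sulfide 13 to give the sulfonium triflate F9, which replaces 14 in step 11.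

**Step 14.** The aryl pivalate, shielded by two ortho methoxy groups, may hydrolyse incompletely; forcing conditions would invite air oxidation of the phenoxide or base-induced opening at C2. The fallback sets out from 18 and comes back at 21. The pivalate is removed reductively while no other ester is present (DIBAL-H, CH2Cl2, −78 °C) to give the free phenol bromide F10. Heck reaction with methyl acrylate under the conditions of step 12 gives the phenol cinnamate F11. Buffered fluoride gives the phenol alcohol methyl ester F12, and LiOH at room temperature, which now has only the methyl ester to cleave, gives 21.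

## Further compounds

F1 | step 11 | 4-[(4-bromo-2-formyl-6-methoxyphenoxy)methyl]-2,6-dimethoxyphenyl 2,2-dimethylpropanoate | COc1cc(Br)cc(C=O)c1OCc1cc(OC)c(OC(=O)C(C)(C)C)c(OC)c1
F2 | step 11 | 4-{[4-bromo-2-methoxy-6-(2-methoxyethenyl)phenoxy]methyl}-2,6-dimethoxyphenyl 2,2-dimethylpropanoate (E/Z mixture) | COC=Cc1cc(Br)cc(OC)c1OCc1cc(OC)c(OC(=O)C(C)(C)C)c(OC)c1
F3 | step 11 | methyl 2-[5-bromo-2-{[3,5-dimethoxy-4-(pivaloyloxy)phenyl]methoxy}-3-methoxyphenyl]acetate | COC(=O)Cc1cc(Br)cc(OC)c1OCc1cc(OC)c(OC(=O)C(C)(C)C)c(OC)c1
F4 | step 11 | methyl 2-[5-bromo-2-{[3,5-dimethoxy-4-(pivaloyloxy)phenyl]methoxy}-3-methoxyphenyl]-2-diazoacetate | COC(=O)C(=[N+]=[N-])c1cc(Br)cc(OC)c1OCc1cc(OC)c(OC(=O)C(C)(C)C)c(OC)c1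
F5 | step 11 | methyl (2S,3R)-5-bromo-2-[3,5-dimethoxy-4-(pivaloyloxy)phenyl]-7-methoxy-2,3-dihydro-1-benzofuran-3-carboxylate (cis) | COc1cc([C@H]2Oc3c(OC)cc(Br)cc3[C@H]2C(=O)OC)cc(OC)c1OC(=O)C(C)(C)C
F6 | step 11 | 4-[(2S,3R)-5-bromo-3-(hydroxymethyl)-7-methoxy-2,3-dihydro-1-benzofuran-2-yl]-2,6-dimethoxyphenyl 2,2-dimethylpropanoate | COc1cc([C@H]2Oc3c(OC)cc(Br)cc3[C@@H]2CO)cc(OC)c1OC(=O)C(C)(C)C
F7 | step 4 | 4-bromo-2-[2-hydroxy-1-(4-methylbenzenesulfonyl)ethyl]-6-methoxyphenol (racemic) | COc1cc(Br)cc(C(CO)S(=O)(=O)c2ccc(C)cc2)c1O
F8 | step 3 | 1-(5-bromo-2-{[tert-butyl(diphenyl)silyl]oxy}-3-methoxyphenyl)-2-{[tert-butyl(diphenyl)silyl]oxy}ethan-1-ol (racemic) | COc1cc(Br)cc(C(O)CO[Si](c2ccccc2)(c2ccccc2)C(C)(C)C)c1O[Si](c1ccccc1)(c1ccccc1)C(C)(C)C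
F9 | step 10 | (2S,5S)-1-{[3,5-dimethoxy-4-(pivaloyloxy)phenyl]methyl}-2,5-dimethylthiolan-1-ium trifluoromethanesulfonate | C[C@H]1CC[C@H](C)[S+]1Cc1cc(OC)c(OC(=O)C(C)(C)C)c(OC)c1.[O-]S(=O)(=O)C(F)(F)F
F10 | step 14 | 4-[(2S,3R)-5-bromo-3-{[tert-butyl(diphenyl)silyl]oxymethyl}-7-methoxy-2,3-dihydro-1-benzofuran-2-yl]-2,6-dimethoxyphenol | COc1cc([C@H]2Oc3c(OC)cc(Br)cc3[C@@H]2CO[Si](c4ccccc4)(c4ccccc4)C(C)(C)C)cc(OC)c1O
F11 | step 14 | methyl (E)-3-[(2S,3R)-3-{[tert-butyl(diphenyl)silyl]oxymethyl}-2-(4-hydroxy-3,5-dimethoxyphenyl)-7-methoxy-2,3-dihydro-1-benzofuran-5-yl]prop-2-enoate | COc1cc([C@H]2Oc3c(OC)cc(/C=C/C(=O)OC)cc3[C@@H]2CO[Si](c4ccccc4)(c4ccccc4)C(C)(C)C)cc(OC)c1O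
F12 | step 14 | methyl (E)-3-[(2S,3R)-2-(4-hydroxy-3,5-dimethoxyphenyl)-3-(hydroxymethyl)-7-methoxy-2,3-dihydro-1-benzofuran-5-yl]prop-2-enoate | COc1cc([C@H]2Oc3c(OC)cc(/C=C/C(=O)OC)cc3[C@@H]2CO)cc(OC)c1O
A1 | alternative 1 | methyl (E)-3-{3-[(2R,3S)-1-{[tert-butyl(dimethyl)silyl]oxy}-3-hydroxy-3-[3,5-dimethoxy-4-(methoxymethoxy)phenyl]propan-2-yl]-5-methoxy-4-(trifluoromethanesulfonyloxy)phenyl}prop-2-enoate | COc1cc([C@@H](O)[C@@H](CO[Si](C)(C)C(C)(C)C)c2cc(/C=C/C(=O)OC)cc(OC)c2OS(=O)(=O)C(F)(F)F)cc(OC)c1OCOC
A2 | alternative 1 | methyl (E)-3-[(2S,3R)-3-{[tert-butyl(dimethyl)silyl]oxymethyl}-2-[3,5-dimethoxy-4-(methoxymethoxy)phenyl]-7-methoxy-2,3-dihydro-1-benzofuran-5-yl]prop-2-enoate | COc1cc([C@H]2Oc3c(OC)cc(/C=C/C(=O)OC)cc3[C@@H]2CO[Si](C)(C)C(C)(C)C)cc(OC)c1OCOC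
A3 | alternative 2 | methyl 3-[(1S,2R)-3-{[tert-butyl(dimethyl)silyl]oxy}-1-[3,5-dimethoxy-4-(methoxymethoxy)phenyl]-1-(4,4,5,5-tetramethyl-1,3,2-dioxaborolan-2-yl)propan-2-yl]-5-methoxy-4-(methoxymethoxy)benzoate | COCOc1c(OC)cc(C(=O)OC)cc1[C@H](CO[Si](C)(C)C(C)(C)C)[C@H](B1OC(C)(C)C(C)(C)O1)c1cc(OC)c(OCOC)c(OC)c1
A4 | alternative 3 | 4-[(2S)-6-bromo-8-methoxy-4-oxo-3,4-dihydro-2H-chromen-2-yl]-2,6-dimethoxyphenyl 2,2-dimethylpropanoate | COc1cc([C@@H]2CC(=O)c3cc(Br)cc(OC)c3O2)cc(OC)c1OC(=O)C(C)(C)C
A5 | alternative 3 | methyl (2S,3S)-5-bromo-2-[3,5-dimethoxy-4-(pivaloyloxy)phenyl]-7-methoxy-2,3-dihydro-1-benzofuran-3-carboxylate (trans) | COc1cc([C@H]2Oc3c(OC)cc(Br)cc3[C@@H]2C(=O)OC)cc(OC)c1OC(=O)C(C)(C)C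
A6 | alternative 3 | 1-(5-bromo-2-hydroxy-3-methoxyphenyl)ethan-1-one | CC(=O)c1cc(Br)cc(OC)c1O
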